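**Retrosynthetic overview**
- The hydroquinone and the E-enone come last, by oxidation of a phenol and of a secondary allylic alcohol. The CH2–C(sp2) bond next to the side-chain ketone is cut back to a methyl ketone and a (Z)-vinyl iodide (palladium-catalysed α-alkenylation).
- The vinyl iodide comes from o-cresol and but-2-yn-1-ol. The hydroxy-enone arm comes from an aldehyde and 2-methylbut-3-yn-2-ol.
- The methyl ketone/aldehyde pair comes from a cis-fused δ-lactone (MeLi opening, then oxidation).
- Key step: the δ-lactone comes from a meso cis-dimethyl bicyclic cyclopentanone by an enantioselective, desymmetrising Baeyer–Villiger ring expansion. This step tells the two arms apart and fixes the absolute configuration of both quaternary carbons.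
- Ring order: the cyclopentane is present from the start (1,2-dimethylcyclopentene); cyclobutanone ([2+2]) → cyclopentanone (CH2N2 ring expansion) → δ-lactone (Baeyer–Villiger), which is then opened.

Assumption: racemic compounds 4 and 5 are drawn as one enantiomer, and the carbinol carbon made in step 7 (oxidised in step 13) is an unassigned mixture of epimers.

**Step 1**
Reactants: 1 1,2-dimethylcyclopentene; 2 trichloroacetyl chloride
Product: 4 rac-(1R,5S)-7,7-dichloro-1,5-dimethylbicyclo[3.2.0]heptan-6-one, via dichloroketene 3 (not isolated)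
Conditions: Zn–Cu couple, POCl3, Et2O, 35 °C
Reagents that add atoms: none
Why: ketene–alkene [2+2] cycloaddition of dichloroketene (made in situ by zinc dehalogenation) with the electron-rich tetrasubstituted alkene; addition across one face of the ring alkene forces the cis ring fusion, so both methyl groups end on the same face (racemic).

**Step 2**
Reactants: 4 rac-(1R,5S)-7,7-dichloro-1,5-dimethylbicyclo[3.2.0]heptan-6-one
Product: 5 rac-(3aR,6aR)-1,1-dichloro-3a,6a-dimethylhexahydropentalen-2(1H)-one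
Conditions: CH2N2 (excess), Et2O/MeOH, 0 → 25 °C
Reagents that add atoms: diazomethane, C=[N+]=[N-]
Why: diazomethane ring expansion of a cyclobutanone (Tiffeneau–Demjanov type 1,2-shift), in which the electron-rich quaternary α-carbon migrates with retention and the CCl2 carbon does not, so the carbonyl ends at the 2-position between CH2 and CCl2.

**Step 3**
Reactants: 5 rac-(3aR,6aR)-1,1-dichloro-3a,6a-dimethylhexahydropentalen-2(1H)-one
Product: 6 (3aR,6aS)-3a,6a-dimethylhexahydropentalen-2(1H)-one (meso)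
Conditions: Zn dust, AcOH, 70 °C
Reagents that add atoms: none
Why: reductive dechlorination of an α,α-dichloro ketone by zinc through the zinc enolate; removing the chlorines makes the ketone meso, so the racemate converges to one achiral compound.

**Step 4**
Reactants: 6 (3aR,6aS)-3a,6a-dimethylhexahydropentalen-2(1H)-one
Product: 7 (4aR,7aR)-4a,7a-dimethylhexahydrocyclopenta[c]pyran-3(1H)-one
Conditions: Sc(OTf)3 (10 mol%), chiral N,N'-dioxide ligand (two pipecolic acid 2,6-diisopropylanilide N-oxides joined by a trimethylene bridge; the ligand antipode that gives (4aR,7aR)-7 is used) (12 mol%), m-CPBA (1.5 equiv), EtOAc, −20 °C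
Reagents that add atoms: 3-chloroperoxybenzoic acid, OOC(=O)c1cccc(Cl)c1
Why: Proposed new method: a scandium tritriflate–chiral N,N'-dioxide complex activates the meso cyclopentanone, m-CPBA adds to give a metal-bound Criegee adduct, and the ligand pocket allows only one of the two enantiotopic CH2–C(=O) bonds to lie antiperiplanar to the O–O bond, so that this CH2 migrates with retention (Baeyer–Villiger ring expansion), the mirror plane is broken and both untouched quaternary carbons become (4aR,7aR); the closest known reactions are Sc(OTf)3/N,N'-dioxide-catalysed desymmetrising Baeyer–Villiger oxidations of prochiral cyclobutanones and of 4-substituted or meso 3,5-disubstituted cyclohexanones, which have not been shown for a cyclopentanone flanked by two quaternary β-carbons.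

**Step 5**
Reactants: 7 (4aR,7aR)-4a,7a-dimethylhexahydrocyclopenta[c]pyran-3(1H)-one
Product: 8 1-[(1R,2R)-2-(hydroxymethyl)-1,2-dimethylcyclopentyl]propan-2-one
Conditions: MeLi (1.05 equiv), THF, −78 °C; H2O
Reagents that add atoms: methyllithium, [Li]C
Why: mono-addition of an organolithium to a δ-lactone; the lithium lactolate does not collapse at −78 °C, so hydrolysis gives the methyl ketone (in equilibrium with its cyclic hemiketal) and the stereocentres are untouched.

**Step 6**
Reactants: 8 1-[(1R,2R)-2-(hydroxymethyl)-1,2-dimethylcyclopentyl]propan-2-one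
Product: 9 (1R,2R)-1,2-dimethyl-2-(2-oxopropyl)cyclopentane-1-carbaldehyde
Conditions: Dess–Martin periodinane, pyridine, CH2Cl2, 0 → 25 °C
Reagents that add atoms: none
Why: Dess–Martin oxidation of the primary neopentyl alcohol (drawn out of the hemiketal equilibrium) under non-basic conditions that avoid aldol closure of the keto aldehyde, which is used at once.

**Step 7**
Reactants: 9 (1R,2R)-1,2-dimethyl-2-(2-oxopropyl)cyclopentane-1-carbaldehyde; 10 2-methylbut-3-yn-2-ol
Product: 13 1-[(1R,2R)-2-[(2E)-1,4-dihydroxy-4-methylpent-2-en-1-yl]-1,2-dimethylcyclopentyl]propan-2-one, via alkenylzirconocene 11 (not isolated), via alkenylzinc 12 (not isolated)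
Conditions: 10, Cp2Zr(H)Cl (2.1 equiv per 10), CH2Cl2, 25 °C; Me2Zn, toluene, −65 °C; 9, 0 °C; H2O
Reagents that add atoms: none
Why: hydrozirconation followed by zirconium-to-zinc transmetalation and alkenylzinc addition to the aldehyde; syn hydrozirconation sets the E alkene, the alkenylzinc adds to the aldehyde and not to the methyl ketone, and the new carbinol centre is an inconsequential epimer mixture.

**Step 8**
Reactants: 14 but-2-yn-1-ol
Product: 16 (2Z)-3-iodobut-2-en-1-ol, via alkenylaluminate 15 (not isolated)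
Conditions: NaAlH2(OCH2CH2OMe)2, THF, 0 → 25 °C; I2, −78 → 0 °C; H2O
Reagents that add atoms: iodine, II
Why: hydroxyl-directed trans-hydroalumination of a propargylic alcohol puts aluminium on C3 anti to the delivered hydride, and iodinolysis with retention gives the Z vinyl iodide.

**Step 9**
Reactants: 16 (2Z)-3-iodobut-2-en-1-ol
Product: 17 (2Z)-1-bromo-3-iodobut-2-ene
Conditions: PBr3 (0.4 equiv), Et2O, 0 °C
Reagents that add atoms: phosphorus tribromide, BrP(Br)Br
Why: SN2 bromination of a primary allylic alcohol, which leaves the alkene geometry and the vinyl iodide intact.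

**Step 10**
Reactants: 18 2-methylphenol; 17 (2Z)-1-bromo-3-iodobut-2-ene
Product: 20 2-[(2Z)-3-iodobut-2-en-1-yl]-6-methylphenol, via sodium 2-methylphenolate 19 (not isolated)
Conditions: NaH, toluene, 0 → 25 °C; 17, 25 °C
Reagents that add atoms: none
Why: ortho C-allylation of a sodium phenolate as a tight ion pair in a non-polar solvent (SN2 at the primary allylic bromide, Z geometry retained); C6 is the only free ortho position, and O-allyl ether and para isomer are removed by chromatography.

**Step 11**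
Reactants: 13 1-[(1R,2R)-2-[(2E)-1,4-dihydroxy-4-methylpent-2-en-1-yl]-1,2-dimethylcyclopentyl]propan-2-one; 20 2-[(2Z)-3-iodobut-2-en-1-yl]-6-methylphenol
Product: 25 (4Z)-1-[(1R,2R)-2-[(2E)-1,4-dihydroxy-4-methylpent-2-en-1-yl]-1,2-dimethylcyclopentyl]-6-(2-hydroxy-3-methylphenyl)-4-methylhex-4-en-2-one, via bis-silyl ether 21 (not isolated), via aryl silyl ether 22 (not isolated), via lithium enolate 23 (not isolated), via tris-silyl ether 24 (not isolated)
Conditions: HN(SiMe3)2, Me3SiOTf (1 mol%), CH2Cl2, 25 °C, then evaporate; LiN(SiMe3)2 (2.2 equiv), THF, −78 °C; Pd2(dba)3 (2.5 mol%), P(t-Bu)3 (6 mol%), 25 °C; citric acid, MeOH, 0 → 25 °C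
Reagents that add atoms: none
Why: palladium-catalysed α-alkenylation of a ketone enolate: transient silylation masks the three hydroxyls, kinetic deprotonation gives the terminal (methyl-side) lithium enolate, coupling with the vinyl iodide retains the Z geometry, and α-protonation plus methanolysis of the silyl ethers gives the β,γ-unsaturated ketone.

**Step 12**
Reactants: 25 (4Z)-1-[(1R,2R)-2-[(2E)-1,4-dihydroxy-4-methylpent-2-en-1-yl]-1,2-dimethylcyclopentyl]-6-(2-hydroxy-3-methylphenyl)-4-methylhex-4-en-2-one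
Product: 26 2-[(2Z)-6-{(1R,2R)-2-[(2E)-1,4-dihydroxy-4-methylpent-2-en-1-yl]-1,2-dimethylcyclopentyl}-3-methyl-5-oxohex-2-en-1-yl]-6-methylcyclohexa-2,5-diene-1,4-dione
Conditions: K2NO(SO3)2 (2.5 equiv), KH2PO4, acetone/H2O, 0 → 25 °C
Reagents that add atoms: potassium nitrosodisulfonate, [K+].[K+].[O]N(S(=O)(=O)[O-])S(=O)(=O)[O-]
Why: Teuber oxidation: the nitroxyl radical oxidises the 2,6-disubstituted phenol at its free para position to the p-quinone and leaves alcohols, alkenes and ketones alone.

**Step 13**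
Reactants: 26 2-[(2Z)-6-{(1R,2R)-2-[(2E)-1,4-dihydroxy-4-methylpent-2-en-1-yl]-1,2-dimethylcyclopentyl}-3-methyl-5-oxohex-2-en-1-yl]-6-methylcyclohexa-2,5-diene-1,4-dione
Product: 28 (2E)-1-[(1R,2R)-2-[(4Z)-6-(2,5-dihydroxy-3-methylphenyl)-4-methyl-2-oxohex-4-en-1-yl]-1,2-dimethylcyclopentyl]-4-hydroxy-4-methylpent-2-en-1-one, via quinone enone 27 (not isolated)
Conditions: Dess–Martin periodinane, pyridine, CH2Cl2, 0 °C; then aq. Na2S2O4, Et2O, 25 °C
Reagents that add atoms: none
Why: Dess–Martin oxidation of the secondary allylic alcohol gives the E-enone (tertiary alcohol and quinone are inert), and dithionite in the work-up reduces only the quinone to the hydroquinone; no base is used, so the 1,5-diketone does not aldolise.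

**Compound list**
1 | 1,2-dimethylcyclopentene | CC1=C(C)CCC1 | starting material
2 | trichloroacetyl chloride | ClC(Cl)(Cl)C(Cl)=O | starting material
3 | dichloroketene | ClC(Cl)=C=O | intermediate
4 | rac-(1R,5S)-7,7-dichloro-1,5-dimethylbicyclo[3.2.0]heptan-6-one (cis-fused) | O=C1[C@@]2(C)CCC[C@@]2(C)C1(Cl)Cl | intermediate
5 | rac-(3aR,6aR)-1,1-dichloro-3a,6a-dimethylhexahydropentalen-2(1H)-one (cis-fused) | O=C1C[C@@]2(C)CCC[C@@]2(C)C1(Cl)Cl | intermediate
6 | (3aR,6aS)-3a,6a-dimethylhexahydropentalen-2(1H)-one (meso, cis-fused) | O=C1C[C@@]2(C)CCC[C@@]2(C)C1 | intermediate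
7 | (4aR,7aR)-4a,7a-dimethylhexahydrocyclopenta[c]pyran-3(1H)-one | O=C1C[C@@]2(C)CCC[C@@]2(C)CO1 | intermediate
8 | 1-[(1R,2R)-2-(hydroxymethyl)-1,2-dimethylcyclopentyl]propan-2-one | CC(=O)C[C@@]1(C)CCC[C@@]1(C)CO | intermediate
9 | (1R,2R)-1,2-dimethyl-2-(2-oxopropyl)cyclopentane-1-carbaldehyde | CC(=O)C[C@@]1(C)CCC[C@@]1(C)C=O | intermediate
10 | 2-methylbut-3-yn-2-ol | CC(C)(O)C#C | starting material
11 | (E)-Cp2Zr(Cl)–CH=CH–CMe2–O–Zr(Cl)Cp2 (alkenylzirconocene, O-zirconated) | CC(C)(O[Zr](Cl)(C1C=CC=C1)C1C=CC=C1)/C=C/[Zr](Cl)(C1C=CC=C1)C1C=CC=C1 | intermediate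
12 | (E)-MeZn–CH=CH–CMe2–O–Zr(Cl)Cp2 (alkenyl(methyl)zinc) | CC(C)(O[Zr](Cl)(C1C=CC=C1)C1C=CC=C1)/C=C/[Zn]C | intermediate
13 | 1-[(1R,2R)-2-[(2E)-1,4-dihydroxy-4-methylpent-2-en-1-yl]-1,2-dimethylcyclopentyl]propan-2-one (carbinol epimers) | CC(=O)C[C@@]1(C)CCC[C@@]1(C)C(O)/C=C/C(C)(C)O | intermediate
14 | but-2-yn-1-ol | CC#CCO | starting material
15 | sodium 2,2-bis(2-methoxyethoxy)-3-methyl-2,5-dihydro-1,2-oxaluminol-2-uide (cyclic Z-alkenylaluminate) | CC1=CCO[Al-]1(OCCOC)OCCOC.[Na+] | intermediate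
16 | (2Z)-3-iodobut-2-en-1-ol | OC/C=C(/C)I | intermediate
17 | (2Z)-1-bromo-3-iodobut-2-ene | BrC/C=C(/C)I | intermediate
18 | 2-methylphenol | Cc1ccccc1O | starting material
19 | sodium 2-methylphenolate | Cc1ccccc1[O-].[Na+] | intermediate
20 | 2-[(2Z)-3-iodobut-2-en-1-yl]-6-methylphenol | Cc1cccc(C/C=C(/C)I)c1O | intermediate
21 | bis(trimethylsilyl) ether of 13 (same configuration) | CC(=O)C[C@@]1(C)CCC[C@@]1(C)C(O[Si](C)(C)C)/C=C/C(C)(C)O[Si](C)(C)C | intermediate
22 | {2-[(2Z)-3-iodobut-2-en-1-yl]-6-methylphenoxy}trimethylsilane | Cc1cccc(C/C=C(/C)I)c1O[Si](C)(C)C | intermediate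
23 | terminal lithium enolate of 21 | [Li+].C=C([O-])C[C@@]1(C)CCC[C@@]1(C)C(O[Si](C)(C)C)/C=C/C(C)(C)O[Si](C)(C)C | intermediate
24 | tris(trimethylsilyl) ether of 25 (same configuration) | Cc1cccc(C/C=C(/C)CC(=O)C[C@@]2(C)CCC[C@@]2(C)C(O[Si](C)(C)C)/C=C/C(C)(C)O[Si](C)(C)C)c1O[Si](C)(C)C | intermediate
25 | (4Z)-1-[(1R,2R)-2-[(2E)-1,4-dihydroxy-4-methylpent-2-en-1-yl]-1,2-dimethylcyclopentyl]-6-(2-hydroxy-3-methylphenyl)-4-methylhex-4-en-2-one | Cc1cccc(C/C=C(/C)CC(=O)C[C@@]2(C)CCC[C@@]2(C)C(O)/C=C/C(C)(C)O)c1O | intermediate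
26 | 2-[(2Z)-6-{(1R,2R)-2-[(2E)-1,4-dihydroxy-4-methylpent-2-en-1-yl]-1,2-dimethylcyclopentyl}-3-methyl-5-oxohex-2-en-1-yl]-6-methylcyclohexa-2,5-diene-1,4-dione | CC1=CC(=O)C=C(C/C=C(/C)CC(=O)C[C@@]2(C)CCC[C@@]2(C)C(O)/C=C/C(C)(C)O)C1=O | intermediate
27 | 2-[(2Z)-6-{(1R,2R)-2-[(2E)-4-hydroxy-4-methylpent-2-enoyl]-1,2-dimethylcyclopentyl}-3-methyl-5-oxohex-2-en-1-yl]-6-methylcyclohexa-2,5-diene-1,4-dione | CC1=CC(=O)C=C(C/C=C(/C)CC(=O)C[C@@]2(C)CCC[C@@]2(C)C(=O)/C=C/C(C)(C)O)C1=O | intermediate
28 | (2E)-1-[(1R,2R)-2-[(4Z)-6-(2,5-dihydroxy-3-methylphenyl)-4-methyl-2-oxohex-4-en-1-yl]-1,2-dimethylcyclopentyl]-4-hydroxy-4-methylpent-2-en-1-one | C/C(=C/Cc1cc(O)cc(C)c1O)CC(=O)C[C@@]1(C)CCC[C@@]1(C)C(=O)/C=C/C(C)(C)O | target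

**Step count and risks**
Total steps: 13. Longest linear sequence: 10 (steps 1–7, then 11–13). The three steps most likely to fail are 4, 7 and 11.

Step 4 (the proposed reaction; a cyclopentanone with two primary α-carbons next to quaternary centres may react slowly or with low ee). The fallback uses known chemistry, sets out from 6 and returns at 7. Ketone 6 is deprotonated enantioselectively with C2-symmetric lithium bis(1-phenylethyl)amide/LiCl in the presence of Me3SiCl (THF, −100 °C; the base enantiomer is chosen to remove the proton on the required side) to give trimethylsilyl enol ether F1. Ozonolysis of F1 (O3, CH2Cl2/MeOH, −78 °C) with NaBH4 reduction gives hydroxy acid F2, which lactonises (TsOH cat., toluene) to 7.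

Step 7 (a hindered α-quaternary aldehyde and an alkyne with a free hydroxyl may make the alkenylzinc addition sluggish). The fallback sets out from 9 and 10 and returns at 13. Alkyne 10 is hydrostannylated (Bu3SnH, PdCl2(PPh3)2 cat., THF) to (E)-alkenylstannane F3, and iodinolysis (I2, CH2Cl2, 0 °C) gives (E)-vinyl iodide F4. Nozaki–Hiyama–Kishi coupling of F4 with 9 (CrCl2, NiCl2 cat., DMSO, 25 °C) adds only to the aldehyde and gives 13.

Step 11 (mono-alkenylation of a methyl ketone enolate; double coupling or migration of the new alkene into conjugation are possible). The fallback inverts the polarity of the bond formation, sets out from 13 and 20 and returns at 24. Compound 13 is silylated under enolising conditions (LiN(SiMe3)2, Me3SiCl, THF, −78 °C) to the tris(trimethylsilyl) compound F5, whose terminal silyl enol ether is brominated (NBS, THF, −78 °C) to bromomethyl ketone F6. Phenol 20 is O-silylated to 22 and converted (t-BuLi, Et2O, −78 °C; ZnCl2) into alkenylzinc chloride F7. Negishi coupling of F6 with F7 (Pd(PPh3)4, THF, 25 °C) gives 24, which is desilylated as in step 11 to 25.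

**Further compounds**
F1 | step 4 | trimethyl{[(3aS,6aR)-3a,6a-dimethyl-1,3a,4,5,6,6a-hexahydropentalen-2-yl]oxy}silane | C[Si](C)(C)OC1=C[C@]2(C)CCC[C@]2(C)C1
F2 | step 4 | 2-[(1R,2R)-2-(hydroxymethyl)-1,2-dimethylcyclopentyl]acetic acid | OC(=O)C[C@@]1(C)CCC[C@@]1(C)CO
F3 | step 7 | (3E)-2-methyl-4-(tributylstannyl)but-3-en-2-ol | CCCC[Sn](CCCC)(CCCC)/C=C/C(C)(C)O
F4 | step 7 | (3E)-4-iodo-2-methylbut-3-en-2-ol | CC(C)(O)/C=C/I
F5 | step 11 | tris(trimethylsilyl) derivative of 13 (terminal silyl enol ether and two silyl ethers) | C=C(O[Si](C)(C)C)C[C@@]1(C)CCC[C@@]1(C)C(O[Si](C)(C)C)/C=C/C(C)(C)O[Si](C)(C)C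
F6 | step 11 | 1-bromo-3-[(1R,2R)-2-{(2E)-4-methyl-1,4-bis[(trimethylsilyl)oxy]pent-2-en-1-yl}-1,2-dimethylcyclopentyl]propan-2-one | BrCC(=O)C[C@@]1(C)CCC[C@@]1(C)C(O[Si](C)(C)C)/C=C/C(C)(C)O[Si](C)(C)C
F7 | step 11 | chloro{(2Z)-4-[3-methyl-2-(trimethylsilyloxy)phenyl]but-2-en-2-yl}zinc | Cc1cccc(C/C=C(/C)[Zn]Cl)c1O[Si](C)(C)C
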